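The route rests on cutting the ten-membered carbocycle at C1–C2 and C9–C10; the C6–C7 bond shared with the lactone ring is closed afterwards. The key step exploits the C1=C10 enal of the ten-membered ring: C10 carries formyl C14 and carbinol C9, and C2 stands cis to C9, the signature of a syn carbometalation of a propiolaldehyde acetal in which C2 arrives as the carbon ligand and C9 as the electrophile. One flask joins a homoallylic cuprate (C2–C6, C15, Z-C4=C5), 3,3-diethoxypropyne (C1, C10, C14) and an α-silyloxy aldehyde (C7–C9), forming two bonds and the C9 stereocentre. The precursor is a Z-5-iodo-3-methylpent-2-enyl silyl ether, used as its lithium cuprate.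

Key step: step 8

Remark: atoms are referred to by germacrane numbering (C6–C5=C4(C15)–C3–C2–C1=C10(C14)–C9–C8–C7, lactone carbons C11–C13). CIP descriptors change where substituent priorities change although no configuration is altered (C8 in 18, C7 between 25/26 and 27). The aldehyde is built from (S)-glycidol, which shortens its preparation.

Step 1
Reactants: 1 4-methyl-5,6-dihydro-2H-pyran-2-one
Product: 2 (Z)-3-methylpent-2-ene-1,5-diol
Conditions: LiAlH4, Et2O, −10 → 0 °C; aq. NaOH work-up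
Reagents that add atoms: none
Why: Hydride reduction of the unsaturated lactone at the acyl carbon opens the ring to the diol, and since the alkene was held inside a six-membered ring the chain ends C3 and C6 must be cis (Z).

Step 2
Reactants: 2 (Z)-3-methylpent-2-ene-1,5-diol
Product: 3 (Z)-5-(tert-butyldimethylsilyloxy)-3-methylpent-3-en-1-ol
Conditions: TBSCl (0.95 equiv), imidazole, CH2Cl2, −20 °C
Reagents that add atoms: tert-butyldimethylsilyl chloride, CC(C)(C)[Si](C)(C)Cl
Why: Kinetic monosilylation should favour the allylic hydroxyl, which is the more acidic one and is flanked only by a planar sp2 carbon; the minor regioisomer and the bis-ether are separable and can be recycled to 2.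

Step 3
Reactants: 3 (Z)-5-(tert-butyldimethylsilyloxy)-3-methylpent-3-en-1-ol
Product: 4 (Z)-tert-butyl[(5-iodo-3-methylpent-2-en-1-yl)oxy]dimethylsilane
Conditions: I2, PPh3, imidazole, CH2Cl2, 0 °C
Reagents that add atoms: iodine, II
Why: Appel-type iodination displaces the alkoxyphosphonium of the primary alcohol by iodide (SN2) under buffered conditions that leave the allylic silyl ether and the alkene geometry untouched.

Step 4
Reactants: 5 (S)-glycidol
Product: 6 (R)-2-[(4-methoxybenzyloxy)methyl]oxirane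
Conditions: NaH, PMBCl, Bu4NI (cat.), THF/DMF, 0 °C → rt
Reagents that add atoms: 4-methoxybenzyl chloride, COc1ccc(CCl)cc1
Why: Williamson etherification at oxygen breaks no bond to the stereocentre; the descriptor changes from S to R only because the ether arm now outranks the oxirane CH2.

Step 5
Reactants: 6 (R)-2-[(4-methoxybenzyloxy)methyl]oxirane
Product: 7 (R)-1-(4-methoxybenzyloxy)but-3-en-2-ol
Conditions: Me3SI (4 equiv), nBuLi, THF, −10 °C → rt
Reagents that add atoms: trimethylsulfonium iodide, C[S+](C)C.[I-]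
Why: Sulfonium-ylide homologation of a terminal epoxide: the ylide opens the oxirane at CH2, and the betaine is deprotonated and expels Me2S to give the allylic alcohol, with the carbinol configuration untouched.

Step 6
Reactants: 7 (R)-1-(4-methoxybenzyloxy)but-3-en-2-ol
Product: 8 (R)-[1-(4-methoxybenzyloxy)but-3-en-2-yloxy]triisopropylsilane
Conditions: TIPSOTf, 2,6-lutidine, CH2Cl2, 0 °C → rt
Reagents that add atoms: triisopropylsilyl triflate, CC(C)[Si](C(C)C)(C(C)C)OS(=O)(=O)C(F)(F)F
Why: Silylation of the secondary alcohol with the silyl triflate installs the bulky, non-chelating group that will later direct the addition to C9.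

Step 7
Reactants: 8 (R)-[1-(4-methoxybenzyloxy)but-3-en-2-yloxy]triisopropylsilane
Product: 9 (S)-3-(4-methoxybenzyloxy)-2-(triisopropylsilyloxy)propanal
Conditions: OsO4 (2 mol%), NaIO4, 2,6-lutidine, dioxane/H2O, rt
Reagents that add atoms: sodium periodate, [Na+].[O-]I(=O)(=O)=O
Why: Lemieux–Johnson cleavage of the terminal vinyl group spares the PMB ether, and the buffered medium keeps the α-silyloxy aldehyde configurationally intact (S only by change of priorities).

Step 8
Reactants: 4 (Z)-tert-butyl[(5-iodo-3-methylpent-2-en-1-yl)oxy]dimethylsilane, 10 3,3-diethoxyprop-1-yne, 9 (S)-3-(4-methoxybenzyloxy)-2-(triisopropylsilyloxy)propanal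
Product: 14 (2S,3R,4E,8Z)-10-(tert-butyldimethylsilyloxy)-4-(diethoxymethyl)-1-(4-methoxybenzyloxy)-8-methyl-2-(triisopropylsilyloxy)deca-4,8-dien-3-ol, via alkyllithium 11 (not isolated), via lithium dialkylcuprate 12 (not isolated), via lithium dialkenylcuprate 13 (not isolated)
Conditions: 4 (2.2 equiv), tBuLi (4.4 equiv), Et2O, −78 °C; CuBr·SMe2 (1.1 equiv), −78 → −40 °C; 10 (2.2 equiv), −50 → −35 °C; 9 (1.0 equiv), −78 → −40 °C; aq. NH4Cl/NH3 quench at −40 °C
Reagents that add atoms: none
Why: Iodine–lithium exchange and transmetalation give R2CuLi, which adds across the alkyne in a concerted syn fashion, the alkyl group (C2) going to the terminal carbon (C1) and copper to the carbon next to the acetal (C10); the alkenyl cuprate then adds 1,2 to aldehyde 9 with retention of alkene geometry, so C1–C2 and C9–C10 are formed with C2 cis to C9 and C14 trans to C2. The closest known reaction type is the carbocupration of propargylic acetals followed by electrophilic capture of the alkenyl cuprate, here with an aldehyde as the electrophile. No ring is closed, so no mode of closure arises. The new stereocentre C9 is controlled by the C8 silyloxy stereocentre through polar Felkin–Anh attack anti to the bulky, non-chelating OTIPS group, which should give the 8,9-anti (8S,9R) carbinol, and six-ring chelation through the PMB oxygen would direct to the same face. The step needs regio- and syn-selective carbometalation (secured by the acetal and the concerted mechanism) and addition to the aldehyde ahead of ethoxide loss to the allenyl ether (secured by keeping the cuprate below about −35 °C). The aldehyde is the limiting component because only one alkenyl ligand of the cuprate is transferred.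

Step 9
Reactants: 14 (2S,3R,4E,8Z)-10-(tert-butyldimethylsilyloxy)-4-(diethoxymethyl)-1-(4-methoxybenzyloxy)-8-methyl-2-(triisopropylsilyloxy)deca-4,8-dien-3-ol, 15 (R)-2-methylbutanoic acid
Product: 16 (2S,3R,4E,8Z)-10-(tert-butyldimethylsilyloxy)-4-(diethoxymethyl)-1-(4-methoxybenzyloxy)-8-methyl-2-(triisopropylsilyloxy)deca-4,8-dien-3-yl (2R)-2-methylbutanoate
Conditions: DCC, DMAP (0.3 equiv), CH2Cl2, 0 °C → rt
Reagents that add atoms: none
Why: Steglich esterification acylates the only free hydroxyl (C9–OH), and carbodiimide activation at low temperature should not racemise the α-stereocentre of the acid.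

Step 10
Reactants: 16 (2S,3R,4E,8Z)-10-(tert-butyldimethylsilyloxy)-4-(diethoxymethyl)-1-(4-methoxybenzyloxy)-8-methyl-2-(triisopropylsilyloxy)deca-4,8-dien-3-yl (2R)-2-methylbutanoate
Product: 17 (2S,3R,4E,8Z)-10-(tert-butyldimethylsilyloxy)-4-(diethoxymethyl)-1-hydroxy-8-methyl-2-(triisopropylsilyloxy)deca-4,8-dien-3-yl (2R)-2-methylbutanoate
Conditions: DDQ, CH2Cl2/aq. NaH2PO4–Na2HPO4 (pH 7), 0 °C
Reagents that add atoms: none
Why: Oxidative PMB cleavage (benzylic hydride abstraction, then hydrolysis) frees the C7 hydroxyl, and the neutral buffer keeps the acetal, both silyl ethers and the ester in place.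

Step 11
Reactants: 17 (2S,3R,4E,8Z)-10-(tert-butyldimethylsilyloxy)-4-(diethoxymethyl)-1-hydroxy-8-methyl-2-(triisopropylsilyloxy)deca-4,8-dien-3-yl (2R)-2-methylbutanoate
Product: 18 (2R,3R,4E,8Z)-10-(tert-butyldimethylsilyloxy)-4-(diethoxymethyl)-8-methyl-1-oxo-2-(triisopropylsilyloxy)deca-4,8-dien-3-yl (2R)-2-methylbutanoate
Conditions: Dess–Martin periodinane, NaHCO3, CH2Cl2, 0 °C → rt
Reagents that add atoms: none
Why: Dess–Martin oxidation under buffered, non-basic conditions should give the C7 aldehyde without C8 epimerisation or β-elimination of the C9 ester (descriptor 2R only by change of priorities).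

Step 12
Reactants: 18 (2R,3R,4E,8Z)-10-(tert-butyldimethylsilyloxy)-4-(diethoxymethyl)-8-methyl-1-oxo-2-(triisopropylsilyloxy)deca-4,8-dien-3-yl (2R)-2-methylbutanoate, 19 methyl acrylate
Product: 20 methyl (4S,5R,6E,10Z)-12-(tert-butyldimethylsilyloxy)-6-(diethoxymethyl)-3-hydroxy-10-methyl-2-methylidene-5-[(2R)-2-methylbutanoyloxy]-4-(triisopropylsilyloxy)dodeca-6,10-dienoate (C3 epimers)
Conditions: DABCO (1 equiv), methyl acrylate (excess), MeOH (3 equiv), 0 °C → rt
Reagents that add atoms: none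
Why: Morita–Baylis–Hillman reaction: the amine–acrylate zwitterion adds to the activated α-oxygenated aldehyde and the amine is expelled, forming C7–C11; the C7 carbinol configuration is irrelevant because C7 becomes trigonal in the next step.

Step 13
Reactants: 20 methyl (4S,5R,6E,10Z)-12-(tert-butyldimethylsilyloxy)-6-(diethoxymethyl)-3-hydroxy-10-methyl-2-methylidene-5-[(2R)-2-methylbutanoyloxy]-4-(triisopropylsilyloxy)dodeca-6,10-dienoate
Product: 21 methyl (2Z,4S,5R,6E,10Z)-2-(bromomethyl)-12-(tert-butyldimethylsilyloxy)-6-(diethoxymethyl)-10-methyl-5-[(2R)-2-methylbutanoyloxy]-4-(triisopropylsilyloxy)dodeca-2,6,10-trienoate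
Conditions: NBS, Me2S (reagent preformed), CH2Cl2, 0 °C → rt
Reagents that add atoms: N-bromosuccinimide, BrN1C(=O)CCC1=O
Why: Corey–Kim-type bromination: bromide displaces the alkoxysulfonium with allylic transposition (SN2′) to give the conjugated primary bromide, normally as the Z isomer (C8 cis to CH2Br), under neutral conditions that spare the acetal and the trisubstituted alkene.

Step 14
Reactants: 21 methyl (2Z,4S,5R,6E,10Z)-2-(bromomethyl)-12-(tert-butyldimethylsilyloxy)-6-(diethoxymethyl)-10-methyl-5-[(2R)-2-methylbutanoyloxy]-4-(triisopropylsilyloxy)dodeca-2,6,10-trienoate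
Product: 22 methyl (2Z,4S,5R,6E,10Z)-2-(bromomethyl)-6-(diethoxymethyl)-12-hydroxy-10-methyl-5-[(2R)-2-methylbutanoyloxy]-4-(triisopropylsilyloxy)dodeca-2,6,10-trienoate
Conditions: CSA (0.1 equiv), EtOH/CH2Cl2, 0 °C
Reagents that add atoms: none
Why: Acid-catalysed solvolysis removes the primary allylic TBS ether far faster than the hindered secondary TIPS ether, and ethanol as solvent makes any exchange at the diethyl acetal degenerate.

Step 15
Reactants: 22 methyl (2Z,4S,5R,6E,10Z)-2-(bromomethyl)-6-(diethoxymethyl)-12-hydroxy-10-methyl-5-[(2R)-2-methylbutanoyloxy]-4-(triisopropylsilyloxy)dodeca-2,6,10-trienoate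
Product: 23 methyl (2Z,4S,5R,6E,10Z)-2-(bromomethyl)-6-(diethoxymethyl)-10-methyl-5-[(2R)-2-methylbutanoyloxy]-12-oxo-4-(triisopropylsilyloxy)dodeca-2,6,10-trienoate
Conditions: Dess–Martin periodinane, NaHCO3, CH2Cl2, 0 °C
Reagents that add atoms: none
Why: Buffered Dess–Martin oxidation of the allylic alcohol gives the C6 enal quickly and without base, so the Z-C4=C5 geometry and the allylic bromide should survive.

Step 16
Reactants: 23 methyl (2Z,4S,5R,6E,10Z)-2-(bromomethyl)-6-(diethoxymethyl)-10-methyl-5-[(2R)-2-methylbutanoyloxy]-12-oxo-4-(triisopropylsilyloxy)dodeca-2,6,10-trienoate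
Product: 25 (1(10)E,4Z,6R,7S,8S,9R)-14,14-diethoxy-9-[(2R)-2-methylbutanoyloxy]-8-(triisopropylsilyloxy)germacra-1(10),4,11(13)-trien-12,6-olide, via cyclised hydroxy ester 24 (not isolated)
Conditions: CrCl2 (8 equiv), THF, rt, slow addition of 23 (final about 0.003 M); aq. NH4Cl work-up
Reagents that add atoms: none
Why: Intramolecular Barbier allylation of the Nozaki–Hiyama type: the allylchromium formed at C13 adds through C7 to the C6 aldehyde in a closed chair-like transition state that closes the ten-membered ring, and the C6 alkoxide lactonises onto the methyl ester; C5 and C8 are expected to lie anti across the new bond (6,7-trans lactone, as is usual for such closures to germacranolides) and the bulky C8 silyloxy group to turn outward, which should set 6R and the C7 configuration of the target.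

Step 17
Reactants: 25 (1(10)E,4Z,6R,7S,8S,9R)-14,14-diethoxy-9-[(2R)-2-methylbutanoyloxy]-8-(triisopropylsilyloxy)germacra-1(10),4,11(13)-trien-12,6-olide
Product: 27 (1(10)E,4Z,6R,7R,8S,9R)-8-hydroxy-9-[(2R)-2-methylbutanoyloxy]-14-oxogermacra-1(10),4,11(13)-trien-12,6-olide (CNP0256845.2), via silyl-protected enal 26 (not isolated)
Conditions: 48% aq. HF, MeCN, 0 °C → rt
Reagents that add atoms: water, O
Why: Aqueous acid first hydrolyses the unsaturated diethyl acetal to the enal and HF then cleaves the secondary TIPS ether; the acidic medium avoids base-induced migration of the C9 acyl group to O8 and should leave the methylene lactone and the enal intact.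

Compound list
1 | 4-methyl-5,6-dihydro-2H-pyran-2-one | CC1=CC(=O)OCC1 | starting material
2 | (Z)-3-methylpent-2-ene-1,5-diol | OC/C=C(/C)CCO | intermediate
3 | (Z)-5-(tert-butyldimethylsilyloxy)-3-methylpent-3-en-1-ol | OCC/C(C)=C\CO[Si](C)(C)C(C)(C)C | intermediate
4 | (Z)-tert-butyl[(5-iodo-3-methylpent-2-en-1-yl)oxy]dimethylsilane | ICC/C(C)=C\CO[Si](C)(C)C(C)(C)C | intermediate
5 | (S)-glycidol | OC[C@H]1CO1 | starting material
6 | (R)-2-[(4-methoxybenzyloxy)methyl]oxirane | COc1ccc(COC[C@H]2CO2)cc1 | intermediate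
7 | (R)-1-(4-methoxybenzyloxy)but-3-en-2-ol | C=C[C@@H](O)COCc1ccc(OC)cc1 | intermediate
8 | (R)-[1-(4-methoxybenzyloxy)but-3-en-2-yloxy]triisopropylsilane | C=C[C@@H](O[Si](C(C)C)(C(C)C)C(C)C)COCc1ccc(OC)cc1 | intermediate
9 | (S)-3-(4-methoxybenzyloxy)-2-(triisopropylsilyloxy)propanal | O=C[C@@H](O[Si](C(C)C)(C(C)C)C(C)C)COCc1ccc(OC)cc1 | intermediate
10 | 3,3-diethoxyprop-1-yne | C#CC(OCC)OCC | starting material
11 | (Z)-5-(tert-butyldimethylsilyloxy)-3-methylpent-3-enyllithium | [Li]CC/C(C)=C\CO[Si](C)(C)C(C)(C)C | intermediate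
12 | lithium bis[(Z)-5-(tert-butyldimethylsilyloxy)-3-methylpent-3-enyl]cuprate (R2CuLi) | [Li+].CC(C)(C)[Si](C)(C)OC/C=C(/C)CC[Cu-]CC/C(C)=C\CO[Si](C)(C)C(C)(C)C | intermediate
13 | lithium bis[(1Z,5Z)-7-(tert-butyldimethylsilyloxy)-1-(diethoxymethyl)-5-methylhepta-1,5-dienyl]cuprate | [Li+].CCOC(OCC)/C(=C/CC/C(C)=C\CO[Si](C)(C)C(C)(C)C)[Cu-]/C(=C\CC/C(C)=C\CO[Si](C)(C)C(C)(C)C)C(OCC)OCC | intermediate
14 | (2S,3R,4E,8Z)-10-(tert-butyldimethylsilyloxy)-4-(diethoxymethyl)-1-(4-methoxybenzyloxy)-8-methyl-2-(triisopropylsilyloxy)deca-4,8-dien-3-ol (germacrane 8S,9R; free 9-OH) | CC(C)(C)[Si](C)(C)OC/C=C(/C)CC/C=C(/C(OCC)OCC)[C@@H](O)[C@@H](O[Si](C(C)C)(C(C)C)C(C)C)COCc1ccc(OC)cc1 | intermediate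
15 | (R)-2-methylbutanoic acid | CC[C@@H](C)C(=O)O | starting material
16 | (2S,3R,4E,8Z)-10-(tert-butyldimethylsilyloxy)-4-(diethoxymethyl)-1-(4-methoxybenzyloxy)-8-methyl-2-(triisopropylsilyloxy)deca-4,8-dien-3-yl (2R)-2-methylbutanoate | CC(C)(C)[Si](C)(C)OC/C=C(/C)CC/C=C(/C(OCC)OCC)[C@@H](OC(=O)[C@H](C)CC)[C@@H](O[Si](C(C)C)(C(C)C)C(C)C)COCc1ccc(OC)cc1 | intermediate
17 | (2S,3R,4E,8Z)-10-(tert-butyldimethylsilyloxy)-4-(diethoxymethyl)-1-hydroxy-8-methyl-2-(triisopropylsilyloxy)deca-4,8-dien-3-yl (2R)-2-methylbutanoate | CC(C)(C)[Si](C)(C)OC/C=C(/C)CC/C=C(/C(OCC)OCC)[C@@H](OC(=O)[C@H](C)CC)[C@@H](O[Si](C(C)C)(C(C)C)C(C)C)CO | intermediate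
18 | (2R,3R,4E,8Z)-10-(tert-butyldimethylsilyloxy)-4-(diethoxymethyl)-8-methyl-1-oxo-2-(triisopropylsilyloxy)deca-4,8-dien-3-yl (2R)-2-methylbutanoate | CC(C)(C)[Si](C)(C)OC/C=C(/C)CC/C=C(/C(OCC)OCC)[C@@H](OC(=O)[C@H](C)CC)[C@@H](O[Si](C(C)C)(C(C)C)C(C)C)C=O | intermediate
19 | methyl acrylate | C=CC(=O)OC | starting material
20 | methyl (4S,5R,6E,10Z)-12-(tert-butyldimethylsilyloxy)-6-(diethoxymethyl)-3-hydroxy-10-methyl-2-methylidene-5-[(2R)-2-methylbutanoyloxy]-4-(triisopropylsilyloxy)dodeca-6,10-dienoate (C3 epimers) | CC(C)(C)[Si](C)(C)OC/C=C(/C)CC/C=C(/C(OCC)OCC)[C@@H](OC(=O)[C@H](C)CC)[C@@H](O[Si](C(C)C)(C(C)C)C(C)C)C(O)C(=C)C(=O)OC | intermediate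
21 | methyl (2Z,4S,5R,6E,10Z)-2-(bromomethyl)-12-(tert-butyldimethylsilyloxy)-6-(diethoxymethyl)-10-methyl-5-[(2R)-2-methylbutanoyloxy]-4-(triisopropylsilyloxy)dodeca-2,6,10-trienoate | CC(C)(C)[Si](C)(C)OC/C=C(/C)CC/C=C(/C(OCC)OCC)[C@@H](OC(=O)[C@H](C)CC)[C@@H](O[Si](C(C)C)(C(C)C)C(C)C)/C=C(\CBr)C(=O)OC | intermediate
22 | methyl (2Z,4S,5R,6E,10Z)-2-(bromomethyl)-6-(diethoxymethyl)-12-hydroxy-10-methyl-5-[(2R)-2-methylbutanoyloxy]-4-(triisopropylsilyloxy)dodeca-2,6,10-trienoate | OC/C=C(/C)CC/C=C(/C(OCC)OCC)[C@@H](OC(=O)[C@H](C)CC)[C@@H](O[Si](C(C)C)(C(C)C)C(C)C)/C=C(\CBr)C(=O)OC | intermediate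
23 | methyl (2Z,4S,5R,6E,10Z)-2-(bromomethyl)-6-(diethoxymethyl)-10-methyl-5-[(2R)-2-methylbutanoyloxy]-12-oxo-4-(triisopropylsilyloxy)dodeca-2,6,10-trienoate | O=C/C=C(/C)CC/C=C(/C(OCC)OCC)[C@@H](OC(=O)[C@H](C)CC)[C@@H](O[Si](C(C)C)(C(C)C)C(C)C)/C=C(\CBr)C(=O)OC | intermediate
24 | cyclised hydroxy ester: ten-membered ring (6R,7S,8S,9R) with free C6–OH (present as its chromium alkoxide) and C7 bearing the 1-(methoxycarbonyl)vinyl group | O[C@@H]1/C=C(/C)CC/C=C(/C(OCC)OCC)[C@@H](OC(=O)[C@H](C)CC)[C@@H](O[Si](C(C)C)(C(C)C)C(C)C)[C@H]1C(=C)C(=O)OC | intermediate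
25 | (1(10)E,4Z,6R,7S,8S,9R)-14,14-diethoxy-9-[(2R)-2-methylbutanoyloxy]-8-(triisopropylsilyloxy)germacra-1(10),4,11(13)-trien-12,6-olide | C=C1C(=O)O[C@@H]2/C=C(/C)CC/C=C(/C(OCC)OCC)[C@@H](OC(=O)[C@H](C)CC)[C@@H](O[Si](C(C)C)(C(C)C)C(C)C)[C@@H]12 | intermediate
26 | (1(10)E,4Z,6R,7S,8S,9R)-9-[(2R)-2-methylbutanoyloxy]-14-oxo-8-(triisopropylsilyloxy)germacra-1(10),4,11(13)-trien-12,6-olide | C=C1C(=O)O[C@@H]2/C=C(/C)CC/C=C(/C=O)[C@@H](OC(=O)[C@H](C)CC)[C@@H](O[Si](C(C)C)(C(C)C)C(C)C)[C@@H]12 | intermediate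
27 | (1(10)E,4Z,6R,7R,8S,9R)-8-hydroxy-9-[(2R)-2-methylbutanoyloxy]-14-oxogermacra-1(10),4,11(13)-trien-12,6-olide (CNP0256845.2) | C=C1C(=O)O[C@@H]2/C=C(/C)CC/C=C(/C=O)[C@@H](OC(=O)[C@H](C)CC)[C@@H](O)[C@@H]12 | target

Total step count: 17. Longest linear sequence: 14 steps (from 5 through steps 4–7, 8 and 9–17). The iodide branch (steps 1–3) is convergent.

Steps most likely to fail

Step 8. The alkenyl cuprate may add too slowly to the hindered aldehyde and, on any warming, lose ethoxide to the allenyl ether; facial selectivity at C9 may also be modest. The fallback separates the two bond formations and sets out from 4 and 10, coming back at 14. The carbocupration is run as in step 8 and cuprate 13 is quenched with iodine at −78 °C to give tert-butyl{[(2Z,6Z)-8,8-diethoxy-7-iodo-3-methylocta-2,6-dien-1-yl]oxy}dimethylsilane F1. F1 and aldehyde 9 are then joined in a Nozaki–Hiyama–Kishi coupling (CrCl2, NiCl2 cat., DMF, rt), which keeps the alkene geometry, tolerates the acetal and silyl ethers and should give the same Felkin adduct 14.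

Step 16. The macrocyclic transition state may give the wrong simple diastereoselection (cis-fused lactone) or poor facial selectivity at C7, and intermolecular coupling may compete. The fallback inverts the geometry of the allyl donor so that C8 sits equatorial in the closed transition state without prior isomerisation; it sets out from aldehyde 18 and comes back at 25. Bromo-Still–Gennari olefination of 18 (methyl bromo[bis(2,2,2-trifluoroethoxy)phosphoryl]acetate, KN(SiMe3)2, 18-crown-6, THF, −78 °C) should give methyl (2E,4S,5R,6E,10Z)-2-bromo-12-(tert-butyldimethylsilyloxy)-6-(diethoxymethyl)-10-methyl-5-[(2R)-2-methylbutanoyloxy]-4-(triisopropylsilyloxy)dodeca-2,6,10-trienoate F2, with C8 cis to the ester. Stille coupling with Bu3SnCH2OH (Pd(PPh3)4, dioxane, 80 °C) gives the (2Z)-2-(hydroxymethyl) trienoate F3. Appel bromination (CBr4, PPh3, CH2Cl2, 0 °C) gives the (2E)-2-(bromomethyl) trienoate F4. Desilylation as in step 14 gives the 12-hydroxy (2E)-bromide F5, and oxidation as in step 15 gives the 12-oxo (2E)-bromide F6. Cyclisation of F6 with CrCl2 (or indium powder in THF/H2O) at high dilution is expected to deliver the 6,7-trans lactone 25.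

Step 12. Amine-induced β-elimination of the C9 carboxylate from aldehyde 18 (through the C8 enolate), or C8 epimerisation, may outrun a slow addition to the hindered α-silyloxy aldehyde. The fallback replaces amine catalysis by a preformed α-metalated acrylate; it sets out from 18 and comes back at 20. Hydroalumination of methyl propiolate with iBu2AlH and N-methylmorpholine N-oxide (THF, 0 °C) gives [1-(methoxycarbonyl)vinyl]diisobutylaluminium, which adds to 18 at 0 °C under non-basic conditions and delivers 20 directly, so no further compound arises (F0).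

Further compounds
F1 | step 8 | tert-butyl{[(2Z,6Z)-8,8-diethoxy-7-iodo-3-methylocta-2,6-dien-1-yl]oxy}dimethylsilane | CCOC(OCC)/C(I)=C/CC/C(C)=C\CO[Si](C)(C)C(C)(C)C
F0 | step 12 | none | none
F2 | step 16 | methyl (2E,4S,5R,6E,10Z)-2-bromo-12-(tert-butyldimethylsilyloxy)-6-(diethoxymethyl)-10-methyl-5-[(2R)-2-methylbutanoyloxy]-4-(triisopropylsilyloxy)dodeca-2,6,10-trienoate | CC(C)(C)[Si](C)(C)OC/C=C(/C)CC/C=C(/C(OCC)OCC)[C@@H](OC(=O)[C@H](C)CC)[C@@H](O[Si](C(C)C)(C(C)C)C(C)C)/C=C(/Br)C(=O)OC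
F3 | step 16 | methyl (2Z,4S,5R,6E,10Z)-12-(tert-butyldimethylsilyloxy)-6-(diethoxymethyl)-2-(hydroxymethyl)-10-methyl-5-[(2R)-2-methylbutanoyloxy]-4-(triisopropylsilyloxy)dodeca-2,6,10-trienoate | CC(C)(C)[Si](C)(C)OC/C=C(/C)CC/C=C(/C(OCC)OCC)[C@@H](OC(=O)[C@H](C)CC)[C@@H](O[Si](C(C)C)(C(C)C)C(C)C)/C=C(/CO)C(=O)OC
F4 | step 16 | methyl (2E,4S,5R,6E,10Z)-2-(bromomethyl)-12-(tert-butyldimethylsilyloxy)-6-(diethoxymethyl)-10-methyl-5-[(2R)-2-methylbutanoyloxy]-4-(triisopropylsilyloxy)dodeca-2,6,10-trienoate | CC(C)(C)[Si](C)(C)OC/C=C(/C)CC/C=C(/C(OCC)OCC)[C@@H](OC(=O)[C@H](C)CC)[C@@H](O[Si](C(C)C)(C(C)C)C(C)C)/C=C(/CBr)C(=O)OC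
F5 | step 16 | methyl (2E,4S,5R,6E,10Z)-2-(bromomethyl)-6-(diethoxymethyl)-12-hydroxy-10-methyl-5-[(2R)-2-methylbutanoyloxy]-4-(triisopropylsilyloxy)dodeca-2,6,10-trienoate | OC/C=C(/C)CC/C=C(/C(OCC)OCC)[C@@H](OC(=O)[C@H](C)CC)[C@@H](O[Si](C(C)C)(C(C)C)C(C)C)/C=C(/CBr)C(=O)OC
F6 | step 16 | methyl (2E,4S,5R,6E,10Z)-2-(bromomethyl)-6-(diethoxymethyl)-10-methyl-5-[(2R)-2-methylbutanoyloxy]-12-oxo-4-(triisopropylsilyloxy)dodeca-2,6,10-trienoate | O=C/C=C(/C)CC/C=C(/C(OCC)OCC)[C@@H](OC(=O)[C@H](C)CC)[C@@H](O[Si](C(C)C)(C(C)C)C(C)C)/C=C(/CBr)C(=O)OC
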